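The numbering used throughout is: chain C1 (CH2Br) to C5; ring A carbons C1' (bears the chain), C2' (CMe2), C3' (CHBr) and C6' (bears the methylidene). Everything rests on cutting ring A at the C6'–C1' bond: once chain carbon C4 is an ester, C1' is the β-carbon of an enoate. An alkenyl radical at C6', released from an acyclic 2-bromoalkene, adds 6-exo to C1' and so closes ring A, installs the exocyclic methylidene and sets the C1' stereocentre under control of a C3' silyl ether in one operation. The precursor is an open-chain (E)-enoate with the gem-dimethyl carbon, a single aldol-derived silyloxy stereocentre and a 2-bromoallyl terminus.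

Key step: step 8

Assumption: the boron promoter made from N-tosyl-D-valine is taken to deliver the 3S aldol with this unbranched aldehyde (the L-valine reagent would give the mirror image); intermediates are discussed with the target locants defined above.

Step 1
Reactants: 1 tert-butyl acetate; 2 2,3-dibromopropene
Product: 4 tert-butyl 4-bromopent-4-enoate, via lithium tert-butyl acetate enolate 3 (not isolated)
Conditions: LiN(i-Pr)2 (1.05 equiv), THF, −78 °C; then 2, −78 → 0 °C
Reagents that add atoms: none
Why: Ester enolate alkylation at the allylic bromide of 2 (SN2, the vinylic bromide being inert), with the tert-butyl ester suppressing Claisen self-condensation.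

Step 2
Reactants: 4 tert-butyl 4-bromopent-4-enoate
Product: 5 4-bromopent-4-enal
Conditions: i-Bu2AlH (1.1 equiv), CH2Cl2, −78 °C; MeOH, then aq. potassium sodium tartrate
Reagents that add atoms: none
Why: Partial ester reduction with i-Bu2AlH stops at the tetrahedral aluminium hemiacetal at −78 °C, which should release the aldehyde only on work-up.

Step 3
Reactants: 5 4-bromopent-4-enal; 6 1-methoxy-2-methyl-1-(trimethylsilyloxy)prop-1-ene
Product: 7 methyl (3S)-6-bromo-3-hydroxy-2,2-dimethylhept-6-enoate
Conditions: N-tosyl-D-valine (1.1 equiv), BH3·THF (1.0 equiv), CH2Cl2, 0 °C → rt; then 5 and 6, −78 °C; pH 7 buffer, then dilute HCl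
Reagents that add atoms: none
Why: Kiyooka variant of the enantioselective Mukaiyama aldol, in which the aldehyde is bound to boron of the valine-derived oxazaborolidinone and the ketene acetal should attack its open face to set the carbinol centre (the later C3') as S, the electron-poor bromoalkene being inert to the B–H promoter at −78 °C.

Step 4
Reactants: 7 methyl (3S)-6-bromo-3-hydroxy-2,2-dimethylhept-6-enoate
Product: 8 methyl (3S)-6-bromo-3-[(tert-butyldimethylsilyl)oxy]-2,2-dimethylhept-6-enoate
Conditions: TBSOTf, 2,6-lutidine, CH2Cl2, 0 °C → rt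
Reagents that add atoms: tert-butyldimethylsilyl trifluoromethanesulfonate, CC(C)(C)[Si](C)(C)OS(=O)(=O)C(F)(F)F
Why: Silylation of the hindered neopentylic alcohol needs the silyl triflate, and the ether both blocks retro-aldol cleavage and provides the bulky equatorial group that steers the key step.

Step 5
Reactants: 8 methyl (3S)-6-bromo-3-[(tert-butyldimethylsilyl)oxy]-2,2-dimethylhept-6-enoate
Product: 9 (3S)-6-bromo-3-[(tert-butyldimethylsilyl)oxy]-2,2-dimethylhept-6-en-1-ol
Conditions: i-Bu2AlH (2.5 equiv), CH2Cl2, −78 → 0 °C; aq. potassium sodium tartrate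
Reagents that add atoms: none
Why: Exhaustive hydride reduction of the hindered ester to the primary alcohol is more dependable than stopping at the aldehyde, and the silyl ether and bromoalkene are untouched.

Step 6
Reactants: 9 (3S)-6-bromo-3-[(tert-butyldimethylsilyl)oxy]-2,2-dimethylhept-6-en-1-ol
Product: 10 (3S)-6-bromo-3-[(tert-butyldimethylsilyl)oxy]-2,2-dimethylhept-6-enal
Conditions: Dess–Martin periodinane, CH2Cl2, 0 °C → rt
Reagents that add atoms: none
Why: Dess–Martin oxidation gives the non-enolisable α-quaternary aldehyde under near-neutral conditions that cannot touch the stereocentre.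

Step 7
Reactants: 10 (3S)-6-bromo-3-[(tert-butyldimethylsilyl)oxy]-2,2-dimethylhept-6-enal; 11 trimethyl phosphonoacetate
Product: 13 methyl (2E,5S)-8-bromo-5-[(tert-butyldimethylsilyl)oxy]-4,4-dimethylnona-2,8-dienoate, via sodium phosphonoacetate carbanion 12 (not isolated)
Conditions: NaH, 11, THF, 0 °C; then 10, 0 °C → rt
Reagents that add atoms: none
Why: Horner–Wadsworth–Emmons olefination with the stabilised phosphonate anion should give the E-enoate, the quaternary α-carbon ruling out enolisation and β-elimination.

Step 8
Reactants: 13 methyl (2E,5S)-8-bromo-5-[(tert-butyldimethylsilyl)oxy]-4,4-dimethylnona-2,8-dienoate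
Product: 14 methyl 2-[(1R,3S)-3-[(tert-butyldimethylsilyl)oxy]-2,2-dimethyl-6-methylidenecyclohexyl]acetate
Conditions: Bu3SnH (1.3 equiv) and AIBN (2,2'-azobis(2-methylpropanenitrile), 0.2 equiv) added by syringe pump over 6 h to 13 in benzene (0.005 M), 80 °C; aq. KF work-up
Reagents that add atoms: none
Why: The tributyltin radical abstracts bromine from the 2-bromoalkene to give a σ-alkenyl radical at C6' (C8 of 13), which adds to the enoate β-carbon C1' (C3 of 13), and the ester-stabilised radical left at chain C5 takes hydrogen from Bu3SnH to carry the chain. The closest known reaction type is the tin hydride-mediated cyclisation of alkenyl radicals onto α,β-unsaturated esters. Ring A closes in the 6-exo-trig mode, and because the radical carbon itself becomes the methylidene-bearing ring carbon the exocyclic alkene is fixed and cannot migrate into the ring. The new stereocentre C1' is controlled by the C3' silyloxy centre through a chair-like transition state with the silyloxy group and the enoate arm both equatorial, which should give the cis (1R,3S) ring. The step needs exo over endo attack and cyclisation over premature reduction; polarity matching of the nucleophilic alkenyl radical with the electron-poor β-carbon, the gem-dimethyl group in the tether, the quaternary C2' that offers no hydrogen for a 1,5-shift, and slow hydride addition at high dilution should secure both.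

Step 9
Reactants: 14 methyl 2-[(1R,3S)-3-[(tert-butyldimethylsilyl)oxy]-2,2-dimethyl-6-methylidenecyclohexyl]acetate
Product: 15 methyl 2-[(1R,3S)-3-hydroxy-2,2-dimethyl-6-methylidenecyclohexyl]acetate
Conditions: HF·pyridine, pyridine, THF, 0 °C → rt
Reagents that add atoms: none
Why: Fluoride-driven desilylation under buffered, non-basic conditions avoids a free alkoxide that could lactonise onto the cis-disposed ester arm.

Step 10
Reactants: 15 methyl 2-[(1R,3S)-3-hydroxy-2,2-dimethyl-6-methylidenecyclohexyl]acetate
Product: 16 methyl 2-[(1R)-2,2-dimethyl-6-methylidene-3-oxocyclohexyl]acetate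
Conditions: Dess–Martin periodinane, CH2Cl2, 0 °C → rt
Reagents that add atoms: none
Why: Dess–Martin oxidation of the secondary alcohol gives the ketone, and C1' is not α to the new carbonyl and so cannot epimerise.

Step 11
Reactants: 16 methyl 2-[(1R)-2,2-dimethyl-6-methylidene-3-oxocyclohexyl]acetate
Product: 17 methyl 2-[(1R,3R)-3-hydroxy-2,2-dimethyl-6-methylidenecyclohexyl]acetate
Conditions: (S)-Me-CBS [(3aS)-1-methyl-3,3-diphenyltetrahydro-1H,3H-pyrrolo[1,2-c][1,3,2]oxazaborole] (0.2 equiv), catecholborane (1.5 equiv), toluene, −78 → −20 °C; MeOH, pH 7 buffer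
Reagents that add atoms: none
Why: Corey–Bakshi–Shibata reduction, in which the catalyst should distinguish the quaternary C2' (large) from the C4' methylene (small) and deliver the 3R alcohol trans to the side chain under reagent control, while catecholborane spares the ester and the methylidene group.

Step 12
Reactants: 17 methyl 2-[(1R,3R)-3-hydroxy-2,2-dimethyl-6-methylidenecyclohexyl]acetate
Product: 18 methyl 2-[(1R,3S)-3-bromo-2,2-dimethyl-6-methylidenecyclohexyl]acetate
Conditions: CBr4, PPh3, CH2Cl2, 0 °C → rt
Reagents that add atoms: carbon tetrabromide, BrC(Br)(Br)Br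
Why: Appel reaction, in which bromide displaces the alkoxyphosphonium group with inversion (SN2), converting the trans 3R alcohol into the 3S bromide cis to the side chain.

Step 13
Reactants: 18 methyl 2-[(1R,3S)-3-bromo-2,2-dimethyl-6-methylidenecyclohexyl]acetate
Product: 19 2-[(1R,3S)-3-bromo-2,2-dimethyl-6-methylidenecyclohexyl]acetaldehyde
Conditions: i-Bu2AlH (1.1 equiv), CH2Cl2, −78 °C; MeOH, then aq. potassium sodium tartrate
Reagents that add atoms: none
Why: Partial ester reduction with i-Bu2AlH at −78 °C should stop at the aluminium hemiacetal and give the aldehyde on work-up, the hindered secondary bromide being inert to the hydride.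

Step 14
Reactants: 19 2-[(1R,3S)-3-bromo-2,2-dimethyl-6-methylidenecyclohexyl]acetaldehyde; 20 ethyl 2-[bis(2,2,2-trifluoroethoxy)phosphoryl]propanoate
Product: 22 ethyl (2Z)-4-[(1R,3S)-3-bromo-2,2-dimethyl-6-methylidenecyclohexyl]-2-methylbut-2-enoate, via potassium phosphonopropanoate carbanion 21 (not isolated)
Conditions: 20, KN(SiMe3)2, 18-crown-6, THF, −78 °C; then 19, −78 °C
Reagents that add atoms: none
Why: Still–Gennari modification of the Horner–Wadsworth–Emmons reaction, in which the electron-poor bis(trifluoroethyl) phosphonate with a dissociated potassium counter-ion eliminates under kinetic control to give the Z trisubstituted enoate.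

Step 15
Reactants: 22 ethyl (2Z)-4-[(1R,3S)-3-bromo-2,2-dimethyl-6-methylidenecyclohexyl]-2-methylbut-2-enoate; 23 dibromomethane
Product: 25 (3Z)-1-bromo-5-[(1R,3S)-3-bromo-2,2-dimethyl-6-methylidenecyclohexyl]-3-methylpent-3-en-2-one, via bromomethyllithium 24 (not isolated)
Conditions: 23 (3 equiv), MeLi·LiBr (2.5 equiv, slow addition to 22 and 23), THF/Et2O, −78 °C; AcOH, −78 °C
Reagents that add atoms: none
Why: Carbenoid acyl substitution, in which bromomethyllithium formed by bromine–lithium exchange beside the ester adds once to the carbonyl and the tetrahedral adduct, stable at −78 °C, should collapse to the bromomethyl ketone only on the cold acidic quench.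

Step 16
Reactants: 25 (3Z)-1-bromo-5-[(1R,3S)-3-bromo-2,2-dimethyl-6-methylidenecyclohexyl]-3-methylpent-3-en-2-one
Product: 26 (2S,3Z)-1-bromo-5-[(1R,3S)-3-bromo-2,2-dimethyl-6-methylidenecyclohexyl]-3-methylpent-3-en-2-ol
Conditions: (S)-Me-CBS [(3aS)-1-methyl-3,3-diphenyltetrahydro-1H,3H-pyrrolo[1,2-c][1,3,2]oxazaborole] (0.5 equiv), catecholborane (1.5 equiv), toluene, −78 °C; MeOH, pH 7 buffer
Reagents that add atoms: none
Why: Corey–Bakshi–Shibata reduction with the α-branched alkenyl group as the large and CH2Br as the small substituent should set C2 as S by reagent control, and catecholborane at low temperature reduces the carbonyl 1,2 without touching the alkenes or the bromides.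

Compound list
1 | tert-butyl acetate | CC(=O)OC(C)(C)C | starting material
2 | 2,3-dibromopropene | C=C(Br)CBr | starting material
3 | lithium tert-butyl acetate enolate (lithium 1-tert-butoxyethen-1-olate) | [Li]OC(=C)OC(C)(C)C | intermediate
4 | tert-butyl 4-bromopent-4-enoate | C=C(Br)CCC(=O)OC(C)(C)C | intermediate
5 | 4-bromopent-4-enal | C=C(Br)CCC=O | intermediate
6 | 1-methoxy-2-methyl-1-(trimethylsilyloxy)prop-1-ene | COC(O[Si](C)(C)C)=C(C)C | starting material
7 | methyl (3S)-6-bromo-3-hydroxy-2,2-dimethylhept-6-enoate | C=C(Br)CC[C@H](O)C(C)(C)C(=O)OC | intermediate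
8 | methyl (3S)-6-bromo-3-[(tert-butyldimethylsilyl)oxy]-2,2-dimethylhept-6-enoate | C=C(Br)CC[C@H](O[Si](C)(C)C(C)(C)C)C(C)(C)C(=O)OC | intermediate
9 | (3S)-6-bromo-3-[(tert-butyldimethylsilyl)oxy]-2,2-dimethylhept-6-en-1-ol | C=C(Br)CC[C@H](O[Si](C)(C)C(C)(C)C)C(C)(C)CO | intermediate
10 | (3S)-6-bromo-3-[(tert-butyldimethylsilyl)oxy]-2,2-dimethylhept-6-enal | C=C(Br)CC[C@H](O[Si](C)(C)C(C)(C)C)C(C)(C)C=O | intermediate
11 | trimethyl phosphonoacetate | COC(=O)CP(=O)(OC)OC | starting material
12 | sodium salt of the trimethyl phosphonoacetate carbanion | [Na+].COC(=O)[CH-]P(=O)(OC)OC | intermediate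
13 | methyl (2E,5S)-8-bromo-5-[(tert-butyldimethylsilyl)oxy]-4,4-dimethylnona-2,8-dienoate | C=C(Br)CC[C@H](O[Si](C)(C)C(C)(C)C)C(C)(C)/C=C/C(=O)OC | intermediate
14 | methyl 2-[(1R,3S)-3-[(tert-butyldimethylsilyl)oxy]-2,2-dimethyl-6-methylidenecyclohexyl]acetate | C=C1CC[C@H](O[Si](C)(C)C(C)(C)C)C(C)(C)[C@@H]1CC(=O)OC | intermediate
15 | methyl 2-[(1R,3S)-3-hydroxy-2,2-dimethyl-6-methylidenecyclohexyl]acetate | C=C1CC[C@H](O)C(C)(C)[C@@H]1CC(=O)OC | intermediate
16 | methyl 2-[(1R)-2,2-dimethyl-6-methylidene-3-oxocyclohexyl]acetate | C=C1CCC(=O)C(C)(C)[C@@H]1CC(=O)OC | intermediate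
17 | methyl 2-[(1R,3R)-3-hydroxy-2,2-dimethyl-6-methylidenecyclohexyl]acetate | C=C1CC[C@@H](O)C(C)(C)[C@@H]1CC(=O)OC | intermediate
18 | methyl 2-[(1R,3S)-3-bromo-2,2-dimethyl-6-methylidenecyclohexyl]acetate | C=C1CC[C@H](Br)C(C)(C)[C@@H]1CC(=O)OC | intermediate
19 | 2-[(1R,3S)-3-bromo-2,2-dimethyl-6-methylidenecyclohexyl]acetaldehyde | C=C1CC[C@H](Br)C(C)(C)[C@@H]1CC=O | intermediate
20 | ethyl 2-[bis(2,2,2-trifluoroethoxy)phosphoryl]propanoate | CCOC(=O)C(C)P(=O)(OCC(F)(F)F)OCC(F)(F)F | starting material
21 | potassium salt of the carbanion of 20 (potassium 2-[bis(2,2,2-trifluoroethoxy)phosphoryl]-1-ethoxy-1-oxopropan-2-ide) | [K+].CCOC(=O)[C-](C)P(=O)(OCC(F)(F)F)OCC(F)(F)F | intermediate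
22 | ethyl (2Z)-4-[(1R,3S)-3-bromo-2,2-dimethyl-6-methylidenecyclohexyl]-2-methylbut-2-enoate | C=C1CC[C@H](Br)C(C)(C)[C@@H]1C/C=C(/C)C(=O)OCC | intermediate
23 | dibromomethane | BrCBr | starting material
24 | bromomethyllithium | [Li]CBr | intermediate
25 | (3Z)-1-bromo-5-[(1R,3S)-3-bromo-2,2-dimethyl-6-methylidenecyclohexyl]-3-methylpent-3-en-2-one | C=C1CC[C@H](Br)C(C)(C)[C@@H]1C/C=C(/C)C(=O)CBr | intermediate
26 | (2S,3Z)-1-bromo-5-[(1R,3S)-3-bromo-2,2-dimethyl-6-methylidenecyclohexyl]-3-methylpent-3-en-2-ol | C=C1CC[C@H](Br)C(C)(C)[C@@H]1C/C=C(/C)[C@H](O)CBr | target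

Total step count: 16. Longest linear sequence: 16 steps (1 to 26); the route is fully linear.

Steps most likely to fail

Step 8. The ring closure may discriminate poorly between the two faces of the enoate, since 1,3-induction across the quaternary carbon is untested, and hydrogen transfer to the alkenyl radical may compete with cyclisation. The fallback enforces the cis relationship geometrically by tying the C3' oxygen to the acceptor as a lactone. It sets out from aldehyde 10: Still–Gennari olefination with methyl bis(2,2,2-trifluoroethyl)phosphonoacetate (KN(SiMe3)2, 18-crown-6, THF, −78 °C) should give methyl (2Z,5S)-8-bromo-5-[(tert-butyldimethylsilyl)oxy]-4,4-dimethylnona-2,8-dienoate F1. Aqueous HF in MeCN then removes the silyl group, and the freed hydroxyl should close onto the Z-ester to give (6S)-6-(3-bromobut-3-en-1-yl)-5,5-dimethyl-5,6-dihydro-2H-pyran-2-one F2. The same tin hydride conditions close ring A onto the lactone β-carbon; because the new ring bridges the lactone, only the cis arrangement can form, giving (1S,5R)-9,9-dimethyl-6-methylidene-2-oxabicyclo[3.3.1]nonan-3-one F3. Methanolysis (K2CO3, MeOH) should open the bridged lactone and return to the route at hydroxy ester 15.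

Step 12. The neopentylic alkoxyphosphonium ion may undergo elimination or methyl migration instead of substitution. The fallback separates activation from displacement and sets out from alcohol 17: Tf2O and 2,6-lutidine in CH2Cl2 at −78 °C should give methyl 2-[(1R,3R)-2,2-dimethyl-6-methylidene-3-(trifluoromethanesulfonyloxy)cyclohexyl]acetate F4. The triflate is then displaced with inversion by a soluble bromide (Bu4NBr, toluene, 0 °C → rt), returning to the route at bromide 18.

Step 15. The thermally fragile carbenoid may add incompletely or twice to the hindered conjugated ester, or methyllithium may add directly. The fallback changes the acyl electrophile to one that forms a chelated, non-collapsing adduct and sets out from ester 22: MeNH(OMe)·HCl and AlMe3 in CH2Cl2 (0 °C → rt) should give (2Z)-4-[(1R,3S)-3-bromo-2,2-dimethyl-6-methylidenecyclohexyl]-N-methoxy-N,2-dimethylbut-2-enamide F5. Bromomethyllithium (CH2Br2, MeLi·LiBr, THF, −78 °C) then adds once to this amide and, after quench, returns to the route at bromomethyl ketone 25.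

Further compounds
F1 | step 8 | methyl (2Z,5S)-8-bromo-5-[(tert-butyldimethylsilyl)oxy]-4,4-dimethylnona-2,8-dienoate | C=C(Br)CC[C@H](O[Si](C)(C)C(C)(C)C)C(C)(C)/C=C\C(=O)OC
F2 | step 8 | (6S)-6-(3-bromobut-3-en-1-yl)-5,5-dimethyl-5,6-dihydro-2H-pyran-2-one | C=C(Br)CC[C@@H]1OC(=O)C=CC1(C)C
F3 | step 8 | (1S,5R)-9,9-dimethyl-6-methylidene-2-oxabicyclo[3.3.1]nonan-3-one | C=C1CC[C@@H]2OC(=O)C[C@H]1C2(C)C
F4 | step 12 | methyl 2-[(1R,3R)-2,2-dimethyl-6-methylidene-3-(trifluoromethanesulfonyloxy)cyclohexyl]acetate | C=C1CC[C@@H](OS(=O)(=O)C(F)(F)F)C(C)(C)[C@@H]1CC(=O)OC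
F5 | step 15 | (2Z)-4-[(1R,3S)-3-bromo-2,2-dimethyl-6-methylidenecyclohexyl]-N-methoxy-N,2-dimethylbut-2-enamide | C=C1CC[C@H](Br)C(C)(C)[C@@H]1C/C=C(/C)C(=O)N(C)OC
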